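**Retrosynthetic overview**

1. Target 11 ⇐ protected biflavone 10, by one-pot removal of four benzyl ethers and the chelated 5-OMe (the 7-OMe stays).
2. 10 ⇐ Suzuki–Miyaura union (C3 of the genkwanin half to C6 of the luteolin half) of 3-borylflavone 9 with 6-iodoluteolin tribenzyl ether 3.
3. 9 ⇐ ynone 7 by the key ring closure: O1–C2 bond formation (demethylative oxyboration) builds ring C of the genkwanin half and places boron on C3.
4. 7 ⇐ 2,4,6-trimethoxybenzoic acid 4 + alkyne 5 (acyl Sonogashira); 3 ⇐ luteolin 1 (tribenzylation, then C6 iodination directed by the free 5-OH).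
5. Ring order: all rings of the luteolin half and all benzene rings are bought; the only ring made is ring C of the genkwanin half (step 4), before the biaryl union.

Assumption: the target SMILES carries no stereodescriptor and has no stereocentre; the C3–C6 biaryl axis is taken as not configurationally defined, so no stereocontrol is needed.

**Route**

Step 1
Reactants: 1 luteolin
Product: 2 7,3′,4′-tri-O-benzylluteolin
Conditions: BnBr (3.3 equiv), K2CO3 (3.5 equiv), DMF, 25 °C
Reagents that add atoms: benzyl bromide (BrCc1ccccc1)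
Why: Williamson ether synthesis in which the three acidic phenols (7, 3′, 4′) are benzylated while the 5-OH, hydrogen-bonded to the C4 carbonyl, stays free at this stoichiometry; no stereocentre is formed.

Step 2
Reactants: 2 7,3′,4′-tri-O-benzylluteolin
Product: 3 6-iodo-7,3′,4′-tri-O-benzylluteolin
Conditions: BnNMe3 ICl2 (1.1 equiv), CaCO3 (1.5 equiv), CH2Cl2/MeOH 5:2, 25 °C
Reagents that add atoms: benzyltrimethylammonium dichloroiodate (C[N+](C)(C)Cc1ccccc1.Cl[I-]Cl)
Why: Electrophilic aromatic iodination, which in 5-hydroxy-7-alkoxyflavones goes ortho to the free chelated phenol (C6, not C8), with CaCO3 taking up HCl and the benzylated ring B and the pyranone being far less nucleophilic.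

Step 3
Reactants: 4 2,4,6-trimethoxybenzoic acid; 5 1-(benzyloxy)-4-ethynylbenzene
Product: 7 ynone 3-[4-(benzyloxy)phenyl]-1-(2,4,6-trimethoxyphenyl)prop-2-yn-1-one, via acid chloride 6 (not isolated)
Conditions: (COCl)2, DMF (cat.), CH2Cl2, 0 → 25 °C, evaporate; then 5, PdCl2(PPh3)2 (2 mol %), CuI (4 mol %), Et3N (1.5 equiv), THF, 25 °C
Reagents that add atoms: none
Why: Acid chloride formation followed by acyl Sonogashira coupling (the aroyl chloride has no α-hydrogen and couples with the copper acetylide at room temperature), leaving all ether groups untouched.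

Step 4
Reactants: 7 ynone 3-[4-(benzyloxy)phenyl]-1-(2,4,6-trimethoxyphenyl)prop-2-yn-1-one
Product: 9 3-Bpin flavone 2-[4-(benzyloxy)phenyl]-5,7-dimethoxy-3-(4,4,5,5-tetramethyl-1,3,2-dioxaborolan-2-yl)-4H-chromen-4-one, via catecholboronate 8 (not isolated)
Conditions: ClBcat (1.5 equiv), toluene, 80 °C; then pinacol (3 equiv), Et3N, 25 °C
Reagents that add atoms: B-chlorocatecholborane (ClB1Oc2ccccc2O1); pinacol (CC(C)(O)C(C)(C)O)
Why: Proposed new method: demethylative trans-oxyboration of an ortho-methoxyaryl ynone (borylative 6-endo cyclisation), in which the boron electrophile ClBcat is expected to add to the alkyne carbon next to the carbonyl (the carbon that takes up I+ in the ICl cyclisation of such ynones), the cationic character at the other alkyne carbon is stabilised by the 4-benzyloxyphenyl group and captured anti by the ortho-methoxy oxygen to form the O1–C2 bond of ring C, chloride removes the methyl group of the oxonium ion as MeCl to leave 3-Bcat flavone 8, and pinacol/Et3N exchanges the labile catecholate for the stable pinacol ester; the closest known reaction types are the catalyst-free ClBcat oxyboration and thioboration of ortho-alkynyl aryl esters and thioanisoles, the BCl3 borylative cyclisation of ortho-alkynylanisoles and the ICl iodocyclisation of ortho-methoxyaryl ynones, and the borylative variant has not been shown for ynones giving 3-borylchromones; no stereocentre is formed.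

Step 5
Reactants: 9 3-Bpin flavone 2-[4-(benzyloxy)phenyl]-5,7-dimethoxy-3-(4,4,5,5-tetramethyl-1,3,2-dioxaborolan-2-yl)-4H-chromen-4-one; 3 6-iodo-7,3′,4′-tri-O-benzylluteolin
Product: 10 protected biflavone 7-(benzyloxy)-2-[3,4-bis(benzyloxy)phenyl]-6-{2-[4-(benzyloxy)phenyl]-5,7-dimethoxy-4-oxo-4H-chromen-3-yl}-5-hydroxy-4H-chromen-4-one
Conditions: Pd(OAc)2 (5 mol %), SPhos (10 mol %), K3PO4 (3 equiv), toluene/H2O 10:1, 90 °C
Reagents that add atoms: none
Why: Suzuki–Miyaura coupling, with the bulky electron-rich biarylphosphine supporting oxidative addition into the hindered iodide and reductive elimination to the tetra-ortho-substituted C3–C6 bond, the free 5-OH tolerated as its phenoxide and all ethers inert; the new axis is not stereodefined in the target.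

Step 6
Reactants: 10 protected biflavone 7-(benzyloxy)-2-[3,4-bis(benzyloxy)phenyl]-6-{2-[4-(benzyloxy)phenyl]-5,7-dimethoxy-4-oxo-4H-chromen-3-yl}-5-hydroxy-4H-chromen-4-one
Product: 11 target, 2-(3,4-dihydroxyphenyl)-5,7-dihydroxy-6-[5-hydroxy-2-(4-hydroxyphenyl)-7-methoxy-4-oxo-4H-chromen-3-yl]-4H-chromen-4-one
Conditions: BCl3 (12 equiv), C6HMe5 (12 equiv), CH2Cl2, −78 → 25 °C; MeOH/H2O quench
Reagents that add atoms: none
Why: Lewis-acid ether cleavage in which BCl3 removes the four benzyl ethers (pentamethylbenzene traps the benzyl cations so the electron-rich rings are not C-benzylated) and, through chelation to the C4 carbonyl, the peri 5-OMe, whereas the unchelated 7-OMe is not cleaved by BCl3.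

**Compound list**

1 | luteolin, 2-(3,4-dihydroxyphenyl)-5,7-dihydroxy-4H-chromen-4-one | O=c1cc(-c2ccc(O)c(O)c2)oc2cc(O)cc(O)c12 | starting material
2 | 7,3′,4′-tri-O-benzylluteolin, 7-(benzyloxy)-2-[3,4-bis(benzyloxy)phenyl]-5-hydroxy-4H-chromen-4-one | O=c1cc(-c2ccc(OCc3ccccc3)c(OCc3ccccc3)c2)oc2cc(OCc3ccccc3)cc(O)c12 | intermediate
3 | 6-iodo-7,3′,4′-tri-O-benzylluteolin, 7-(benzyloxy)-2-[3,4-bis(benzyloxy)phenyl]-5-hydroxy-6-iodo-4H-chromen-4-one | O=c1cc(-c2ccc(OCc3ccccc3)c(OCc3ccccc3)c2)oc2cc(OCc3ccccc3)c(I)c(O)c12 | intermediate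
4 | 2,4,6-trimethoxybenzoic acid | COc1cc(OC)c(C(=O)O)c(OC)c1 | starting material
5 | 1-(benzyloxy)-4-ethynylbenzene | C#Cc1ccc(OCc2ccccc2)cc1 | starting material
6 | 2,4,6-trimethoxybenzoyl chloride (not isolated) | COc1cc(OC)c(C(=O)Cl)c(OC)c1 | intermediate
7 | ynone, 3-[4-(benzyloxy)phenyl]-1-(2,4,6-trimethoxyphenyl)prop-2-yn-1-one | COc1cc(OC)c(C(=O)C#Cc2ccc(OCc3ccccc3)cc2)c(OC)c1 | intermediate
8 | 3-Bcat flavone, 3-(1,3,2-benzodioxaborol-2-yl)-2-[4-(benzyloxy)phenyl]-5,7-dimethoxy-4H-chromen-4-one (not isolated) | COc1cc(OC)c2c(=O)c(B3Oc4ccccc4O3)c(-c3ccc(OCc4ccccc4)cc3)oc2c1 | intermediate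
9 | 3-Bpin flavone, 2-[4-(benzyloxy)phenyl]-5,7-dimethoxy-3-(4,4,5,5-tetramethyl-1,3,2-dioxaborolan-2-yl)-4H-chromen-4-one | COc1cc(OC)c2c(=O)c(B3OC(C)(C)C(C)(C)O3)c(-c3ccc(OCc4ccccc4)cc3)oc2c1 | intermediate
10 | protected biflavone, 7-(benzyloxy)-2-[3,4-bis(benzyloxy)phenyl]-6-{2-[4-(benzyloxy)phenyl]-5,7-dimethoxy-4-oxo-4H-chromen-3-yl}-5-hydroxy-4H-chromen-4-one | COc1cc(OC)c2c(=O)c(-c3c(OCc4ccccc4)cc4oc(-c5ccc(OCc6ccccc6)c(OCc6ccccc6)c5)cc(=O)c4c3O)c(-c3ccc(OCc4ccccc4)cc3)oc2c1 | intermediate
11 | target, 2-(3,4-dihydroxyphenyl)-5,7-dihydroxy-6-[5-hydroxy-2-(4-hydroxyphenyl)-7-methoxy-4-oxo-4H-chromen-3-yl]-4H-chromen-4-one | COc1cc(O)c2c(=O)c(-c3c(O)cc4oc(-c5ccc(O)c(O)c5)cc(=O)c4c3O)c(-c3ccc(O)cc3)oc2c1 | target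

**Totals**

Total step count: 6 (convergent).
Longest linear sequence: 4 steps (1 → 2 → 3 → 10 → 11, or 4/5 → 7 → 9 → 10 → 11).

**Three steps most likely to fail, with fallbacks**

Step 4 (the new oxyboration). ClBcat may sit on the ynone carbonyl and only demethylate the ortho-methoxy group, giving the unborylated flavone after work-up. It may also partly cleave the 4′-O-benzyl or peri-methoxy group, which would be harmless because both are removed in step 6. Fallback with known chemistry: starting from 7, ICl (1.5 equiv, CH2Cl2, −78 °C) effects the established demethylative iodocyclisation to 2-[4-(benzyloxy)phenyl]-3-iodo-5,7-dimethoxy-4H-chromen-4-one F1. Miyaura borylation of this iodide (B2pin2, PdCl2(dppf), KOAc, dioxane, 85 °C) comes back to the route at 9.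

Step 5 (hindered Suzuki coupling). Protodeboronation of 9 or slow transmetalation towards the doubly ortho-oxygenated partner may dominate. Fallback: change the nucleophile from boron to zinc. Starting from 7, the iodoflavone F1 is made as described above. Zinc insertion (Zn dust, LiCl, THF, 40 °C) gives {2-[4-(benzyloxy)phenyl]-5,7-dimethoxy-4-oxo-4H-chromen-3-yl}zinc iodide F2. Negishi coupling of this zinc reagent with 3 (phenol first deprotonated with NaH; Pd(OAc)2, RuPhos, THF, 60 °C) comes back to the route at 10.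

Step 3 (acyl Sonogashira with a doubly ortho-substituted, electron-rich aroyl chloride). Oxidative addition may be slow or decarbonylation may compete. Fallback: starting from 5, deprotonation (n-BuLi, THF, −78 °C) and addition to commercial 2,4,6-trimethoxybenzaldehyde gives racemic 3-[4-(benzyloxy)phenyl]-1-(2,4,6-trimethoxyphenyl)prop-2-yn-1-ol F3. Oxidation of this alcohol with MnO2 (CH2Cl2, 25 °C) comes back to the route at 7.

**Further compounds**

F1 | step 4 | 2-[4-(benzyloxy)phenyl]-3-iodo-5,7-dimethoxy-4H-chromen-4-one | COc1cc(OC)c2c(=O)c(I)c(-c3ccc(OCc4ccccc4)cc3)oc2c1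
F2 | step 5 | {2-[4-(benzyloxy)phenyl]-5,7-dimethoxy-4-oxo-4H-chromen-3-yl}zinc iodide | COc1cc(OC)c2c(=O)c([Zn]I)c(-c3ccc(OCc4ccccc4)cc3)oc2c1
F3 | step 3 | 3-[4-(benzyloxy)phenyl]-1-(2,4,6-trimethoxyphenyl)prop-2-yn-1-ol (racemic) | COc1cc(OC)c(C(O)C#Cc2ccc(OCc3ccccc3)cc2)c(OC)c1
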